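**Retrosynthetic overview**
- Target ⇒ a (Z)-enediynone, whose two alkynes are held by the three-carbon unit C1(=O)–C2(azulenyl)=C3(Me), plus 3-ethynylguaiazulene. One rhodium-catalysed [2+2+2] cycloaddition closes the benzene ring and the cyclopentenone ring of the indenone together, with both azulenes already in place.
- Enediynone ⇒ ester-to-propynyl-ketone conversion (C1–C7a) and Sonogashira coupling with 2-methylbut-3-yn-2-ol (C3–C3a) on the Z-enol triflate of ethyl 2-guaiazulenylacetoacetate. The Z geometry is the only stereochemical element of the route.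
- Ketoester ⇒ guaiazulene + ethyl diazoacetoacetate (carbenoid C–H functionalisation at C3 of guaiazulene makes the C2–azulenyl bond).
- 3-Ethynylguaiazulene ⇒ guaiazulene + TIPS-EBX (gold-catalysed C–H alkynylation, then desilylation).
- Ring order: the four azulene rings are bought as guaiazulene; the six- and five-membered rings of the indenone are formed last, in the same operation.

Assumption: the target has no stereocentre and its SMILES fixes no configuration at the two aryl–azulenyl axes, so it is made as the achiral constitution drawn with no enantioselective step; ethyl 2-diazo-3-oxobutanoate, TIPS-EBX and prop-1-ynyllithium are taken as bought.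

Abbreviation: Gu = 5-(propan-2-yl)-3,8-dimethylazulen-1-yl (the guaiazulen-3-yl group).

**Step 1**
Reactants: 1 guaiazulene (1,4-dimethyl-7-(propan-2-yl)azulene); 2 ethyl 2-diazo-3-oxobutanoate
Product: 3 ethyl 2-Gu-3-oxobutanoate (racemic, enolisable CH)
Conditions: Rh2(OAc)4 (1 mol %), slow addition of 2, ClCH2CH2Cl, 70 °C
Reagents that add atoms: none
Why: The electrophilic rhodium carbenoid from 2 is attacked by C3 of guaiazulene, the most nucleophilic carbon of the azulene, and proton loss from the azulenium zwitterion gives the formal C–H insertion product (carbenoid C–H functionalisation of an electron-rich arene); the new CH centre is enolisable and needs no control.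

**Step 2**
Reactants: 3 ethyl 2-Gu-3-oxobutanoate
Product: 5 ethyl (2Z)-2-Gu-3-[(trifluoromethanesulfonyl)oxy]but-2-enoate, via sodium Z-enolate 4 (not isolated)
Conditions: NaH, THF, 0 °C; then PhNTf2, 0 °C → rt; aq NH4Cl
Reagents that add atoms: N-phenylbis(trifluoromethanesulfonimide), O=S(=O)(N(c1ccccc1)S(=O)(=O)C(F)(F)F)C(F)(F)F
Why: Enol triflate formation: O-sulfonylation of the sodium-chelated U-shaped enolate 4 places the triflate cis to the ester, which fixes the Z geometry that later holds the two alkynes on the same side; no stereocentre is formed.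

**Step 3**
Reactants: 5 ethyl (2Z)-2-Gu-3-[(trifluoromethanesulfonyl)oxy]but-2-enoate; 6 2-methylbut-3-yn-2-ol
Product: 7 ethyl (2Z)-2-Gu-6-hydroxy-3,6-dimethylhept-2-en-4-ynoate
Conditions: Pd(PPh3)2Cl2 (5 mol %), CuI (10 mol %), Et3N, THF, rt
Reagents that add atoms: none
Why: Sonogashira coupling of the activated β-triflyloxy enoate proceeds by oxidative addition and reductive elimination with retention of the alkene geometry, and the free tertiary alcohol is tolerated.

**Step 4**
Reactants: 7 ethyl (2Z)-2-Gu-6-hydroxy-3,6-dimethylhept-2-en-4-ynoate; 8 prop-1-ynyllithium (CH3C≡CLi)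
Product: 9 (5Z)-5-Gu-9-hydroxy-6,9-dimethyldec-5-ene-2,7-diyn-4-one
Conditions: 8 (3.5 equiv), BF3·OEt2 (3.5 equiv), THF, −78 °C; then 7, −78 °C; aq NH4Cl
Reagents that add atoms: none
Why: Yamaguchi ynone synthesis: the alkynyl trifluoroborate formed from 8 and BF3·OEt2 adds once to the ester and the boron-bound tetrahedral adduct survives until the quench, so no tertiary alcohol forms; one equivalent of 8 is spent on the hydroxyl group and the Z alkene is untouched.

**Step 5**
Reactants: 1 guaiazulene; 10 TIPS-EBX (1-[(triisopropylsilyl)ethynyl]-1,2-benziodoxol-3(1H)-one)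
Product: 12 1-ethynyl-5-(propan-2-yl)-3,8-dimethylazulene (3-ethynylguaiazulene), via silylalkyne 11 (not isolated)
Conditions: AuCl (5 mol %), MeCN, rt; then Bu4NF, THF, 0 °C → rt
Reagents that add atoms: none
Why: Gold-catalysed electrophilic C–H alkynylation with the ethynylbenziodoxolone takes place at C3 of guaiazulene, the only free nucleophilic position, and fluoride then cleaves the C–Si bond of 11 to give the terminal alkyne.

**Step 6**
Reactants: 9 (5Z)-5-Gu-9-hydroxy-6,9-dimethyldec-5-ene-2,7-diyn-4-one; 12 3-ethynylguaiazulene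
Product: 13 2,6-di-Gu-4-(2-hydroxypropan-2-yl)-3,7-dimethyl-1H-inden-1-one (target)
Conditions: [Rh(cod)2]BF4 (10 mol %), rac-BINAP (10 mol %), H2 pre-activation, 12 (2 equiv), slow addition of 9, ClCH2CH2Cl, rt → 40 °C
Reagents that add atoms: none
Why: Proposed new method: cationic monovalent rhodium couples the two alkynes of 9, which the Z alkene and the ketone hold close together, to a rhodacyclopentadiene that already contains the five-membered carbocycle, 12 then inserts and reductive elimination closes the benzene ring, with the bulky azulenyl carbon expected next to the methyl-bearing terminus and not next to the quaternary carbinol terminus; the closest known reaction type is the rhodium-catalysed [2+2+2] cycloaddition of 2-alkynylaryl alkynyl ketones with monoalkynes that gives fluorenones; no stereocentre is formed and the two aryl–azulenyl axes are not controlled.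

**Compound list**
1 | guaiazulene (1,4-dimethyl-7-(propan-2-yl)azulene) | c1cc(C)c2cc(C(C)C)ccc(C)c1-2 | starting material
2 | ethyl 2-diazo-3-oxobutanoate | CCOC(=O)C(=[N+]=[N-])C(C)=O | starting material
3 | ethyl 2-Gu-3-oxobutanoate (racemic) | CCOC(=O)C(C(C)=O)c1cc(C)c2cc(C(C)C)ccc(C)c1-2 | intermediate
4 | sodium (2Z)-4-ethoxy-3-Gu-4-oxobut-2-en-2-olate (sodium Z-enolate of 3) | CCOC(=O)/C(c1cc(C)c2cc(C(C)C)ccc(C)c1-2)=C(/C)[O-].[Na+] | intermediate
5 | ethyl (2Z)-2-Gu-3-[(trifluoromethanesulfonyl)oxy]but-2-enoate | CCOC(=O)/C(c1cc(C)c2cc(C(C)C)ccc(C)c1-2)=C(/C)OS(=O)(=O)C(F)(F)F | intermediate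
6 | 2-methylbut-3-yn-2-ol | CC(C)(O)C#C | starting material
7 | ethyl (2Z)-2-Gu-6-hydroxy-3,6-dimethylhept-2-en-4-ynoate | CCOC(=O)/C(c1cc(C)c2cc(C(C)C)ccc(C)c1-2)=C(/C)C#CC(C)(C)O | intermediate
8 | prop-1-ynyllithium | [Li]C#CC | starting material
9 | (5Z)-5-Gu-9-hydroxy-6,9-dimethyldec-5-ene-2,7-diyn-4-one | CC#CC(=O)/C(c1cc(C)c2cc(C(C)C)ccc(C)c1-2)=C(/C)C#CC(C)(C)O | intermediate
10 | TIPS-EBX, 1-[(triisopropylsilyl)ethynyl]-1,2-benziodoxol-3(1H)-one | CC(C)[Si](C#CI1OC(=O)c2ccccc12)(C(C)C)C(C)C | starting material
11 | [(Gu)ethynyl]tri(propan-2-yl)silane | CC(C)[Si](C#Cc1cc(C)c2cc(C(C)C)ccc(C)c1-2)(C(C)C)C(C)C | intermediate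
12 | 1-ethynyl-5-(propan-2-yl)-3,8-dimethylazulene (3-ethynylguaiazulene) | C#Cc1cc(C)c2cc(C(C)C)ccc(C)c1-2 | intermediate
13 | 2,6-di-Gu-4-(2-hydroxypropan-2-yl)-3,7-dimethyl-1H-inden-1-one | CC1=C(c2cc(C)c3cc(C(C)C)ccc(C)c2-3)C(=O)c2c(C)c(-c3cc(C)c4cc(C(C)C)ccc(C)c3-4)cc(C(C)(C)O)c21 | target

**Totals**
Total step count: 6. Longest linear sequence: 5 steps (steps 1, 2, 3, 4 and 6).

**Steps most likely to fail**

Step 6 (most at risk). The insertion of 12 may go with the wrong orientation, since the polarisation of the azulenyl alkyne works against the steric preference. The cis-enynone 9 may also be diverted to a furyl carbenoid. Fallback: tie the alkyne to the tertiary hydroxyl group through a temporary silicon tether, so that the cycloaddition is fully intramolecular and the orientation is fixed. It sets out from 12 and 9. LiN(SiMe3)2 in THF at −78 °C converts 12 into lithium 2-Gu-ethynide F1, which is added to excess Me2SiCl2 to give chloro(dimethyl)[(Gu)ethynyl]silane F2. F2 silylates the tertiary alcohol of 9 (imidazole, CH2Cl2) to give the silyl ether triyne F3. The rhodium catalyst of step 6 (or CpCo(CO)2 with light) closes F3 to the siloxane-bridged indenone F4, in which the tether forces the azulenyl carbon to bond to the methyl-bearing carbon. Bu4NF in wet THF at 60 °C then cleaves the Si–O bond and protodesilylates C5, which comes back to the route at 13.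

Step 1. The acceptor/acceptor carbenoid may attack the seven-membered ring or react sluggishly with the azulene. Fallback: build the ketoester in two C–C bond formations. It sets out from 1: copper-catalysed insertion of ethyl diazoacetate (Cu(acac)2, CH2Cl2, reflux) gives ethyl 2-Gu-acetate F5. LiN(SiMe3)2 (2.2 equiv, THF, −78 °C) gives the lithium enolate F6, which is C-acetylated with 1-acetylimidazole and quenched with aq NH4Cl, coming back to the route at 3.

Step 4. The hindered tetrasubstituted ester may react slowly, or BF3 may ionise the azulene-conjugated tertiary propargylic alkoxide. Fallback: acyl transfer through an isolated Weinreb amide without a Lewis acid. It sets out from 7: MeNH(OMe)·HCl and iPrMgCl (THF, −20 °C) give the (2Z)-N-methoxy-N-methylamide F7. CH3C≡CMgBr (THF, 0 °C) then adds once to the chelated amide, coming back to the route at 9.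

**Further compounds**
F1 | step 6 | lithium 2-Gu-ethynide | [Li]C#Cc1cc(C)c2cc(C(C)C)ccc(C)c1-2
F2 | step 6 | chloro(dimethyl)[(Gu)ethynyl]silane | C[Si](C)(Cl)C#Cc1cc(C)c2cc(C(C)C)ccc(C)c1-2
F3 | step 6 | (5Z)-5-Gu-6,9-dimethyl-9-({dimethyl[(Gu)ethynyl]silyl}oxy)dec-5-ene-2,7-diyn-4-one | CC#CC(=O)/C(c1cc(C)c2cc(C(C)C)ccc(C)c1-2)=C(/C)C#CC(C)(C)O[Si](C)(C)C#Cc1cc(C)c2cc(C(C)C)ccc(C)c1-2
F4 | step 6 | siloxane-bridged indenone: 13 with the carbinol oxygen and C5 of the indenone joined through SiMe2 (five-membered oxasilole ring C4–CMe2–O–SiMe2–C5) | CC1=C(c2cc(C)c3cc(C(C)C)ccc(C)c2-3)C(=O)c2c(C)c(-c3cc(C)c4cc(C(C)C)ccc(C)c3-4)c3[Si](C)(C)OC(C)(C)c3c21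
F5 | step 1 | ethyl 2-Gu-acetate | CCOC(=O)Cc1cc(C)c2cc(C(C)C)ccc(C)c1-2
F6 | step 1 | lithium enolate of ethyl 2-Gu-acetate | CCOC([O-])=Cc1cc(C)c2cc(C(C)C)ccc(C)c1-2.[Li+]
F7 | step 4 | (2Z)-2-Gu-6-hydroxy-N-methoxy-N,3,6-trimethylhept-2-en-4-ynamide | CON(C)C(=O)/C(c1cc(C)c2cc(C(C)C)ccc(C)c1-2)=C(/C)C#CC(C)(C)O
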